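The oxolane ring (O1, C2–C5) is read as a reduced γ-lactone. Its C2–O1 unit is the carbonyl of a silyl-protected syringaldehyde, C5 is an ester carbon, and C3 and C4 are the γ- and central carbons of a 2-(methoxycarbonyl)allyl boronate that already carries the C3 oxymethyl arm. One catalytic asymmetric allylboration–lactonisation forms C2–C3 and O1–C5, closes the ring and sets C2 and C3 trans. The precursor is a geometrically pure (Z)-boronate with the arm trans to CH2–B. The methylene left by the allyl shift becomes the benzylic carbon on C4; silyl groups on all three hydroxyls let one fluoride step replace hydrogenolysis, which would endanger the benzylic C2–O1 bond.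

Key step: step 4

Remark: ring atoms are numbered O1, C2 (aryl), C3 (oxymethyl arm), C4 (benzyl), C5 throughout; TBS = tert-butyldimethylsilyl, TIPS = triisopropylsilyl; compounds 1 and 3 are taken as purchased, and the sense of induction of the phosphoric acid is assigned by analogy with simple allylboration (both antipodes of the acid are available).

Step 1
Reactants: 1 tert-butyldimethyl(prop-2-yn-1-yloxy)silane
Product: 2 methyl 4-[(tert-butyldimethylsilyl)oxy]but-2-ynoate
Conditions: n-BuLi, THF, −78 °C; then ClCO2Me, −78 → 0 °C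
Reagents that add atoms: methyl chloroformate, COC(=O)Cl
Why: Deprotonation of the terminal alkyne and C-acylation of the lithium acetylide with a chloroformate (acetylide carboxylation) is a standard entry to 2-alkynoates, and the silyl ether is inert to n-BuLi at −78 °C.

Step 2
Reactants: 2 methyl 4-[(tert-butyldimethylsilyl)oxy]but-2-ynoate; 3 2-(iodomethyl)-4,4,5,5-tetramethyl-1,3,2-dioxaborolane
Product: 5 methyl (Z)-4-[(tert-butyldimethylsilyl)oxy]-2-[(4,4,5,5-tetramethyl-1,3,2-dioxaborolan-2-yl)methyl]but-2-enoate, via alkenylalane 4 (not isolated)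
Conditions: i-Bu2AlH, HMPA, THF, 0 °C; then 3, 0 °C → rt
Reagents that add atoms: none
Why: Conjugate cis-hydroalumination of an ynoate by the i-Bu2AlH·HMPA complex followed by C-alkylation of the α-aluminoacrylate with an α-iodo boronate: hydride and aluminium add to the same side of the triple bond and the borylmethyl group replaces aluminium with retention, so the arm ends up trans to CH2–B (the Z isomer), provided the alkenylalane is trapped cold before it can equilibrate through its allenolate form.

Step 3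
Reactants: 6 syringaldehyde
Product: 7 3,5-dimethoxy-4-[(triisopropylsilyl)oxy]benzaldehyde
Conditions: TIPSCl, imidazole, DMF, rt
Reagents that add atoms: triisopropylsilyl chloride, CC(C)[Si](Cl)(C(C)C)C(C)C
Why: Imidazole-promoted silylation of a phenol gives a bulky, fluoride-labile ether that tolerates hydride, Lewis acid and aqueous base later on, and whose oxygen, twisted out of conjugation between two methoxy groups, donates little, which keeps the aldehyde electrophilic and the later benzylic ether reluctant to ionise.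

Step 4
Reactants: 5 methyl (Z)-4-[(tert-butyldimethylsilyl)oxy]-2-[(4,4,5,5-tetramethyl-1,3,2-dioxaborolan-2-yl)methyl]but-2-enoate; 7 3,5-dimethoxy-4-[(triisopropylsilyl)oxy]benzaldehyde
Product: 9 (4R,5S)-4-{[(tert-butyldimethylsilyl)oxy]methyl}-5-{3,5-dimethoxy-4-[(triisopropylsilyl)oxy]phenyl}-3-methylideneoxolan-2-one, via borate ester 8 (not isolated)
Conditions: (S)-TRIP [(S)-3,3'-bis(2,4,6-triisopropylphenyl)-1,1'-binaphthyl-2,2'-diyl hydrogen phosphate] (10 mol%), 4 Å MS, PhMe, 0 °C → rt
Reagents that add atoms: none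
Why: Proposed new method: the phosphoric acid hydrogen-bonds to a dioxaborolane oxygen of 5 and so raises the Lewis acidity of boron, the aldehyde oxygen binds boron, and the γ-carbon is delivered to the carbonyl carbon through a closed six-membered chair with allylic transposition to give borate 8, whose oxygen then displaces methoxide from the neighbouring ester. The closest known reactions are the chiral phosphoric acid-catalysed allyl- and crotylboration of aldehydes with pinacol boronates and the thermal or acid-promoted 2-(alkoxycarbonyl)allylboration–lactonisation; merging them on a γ-substituted, ester-deactivated boronate is the untested part. The lactone ring closes at O1–C5 by 5-exo-trig acyl substitution. C3 is fixed relative to C2 by the alkene geometry of 5, because the arm, trans to CH2–B, sits equatorial in the chair and this gives the anti adduct and hence the trans lactone; C2 is fixed by the catalyst, the (S)-acid being expected to expose the Si face of 7. The step needs enantiofacial and anti selectivity, secured by the catalyst and by the geometrically pure boronate, and lactonisation through the C2 oxygen alone, secured by the silyl cap on the arm oxygen. The uncatalysed reaction of such ester-bearing boronates is slow at room temperature, so a racemic background channel should not compete.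

Step 5
Reactants: 9 (4R,5S)-4-{[(tert-butyldimethylsilyl)oxy]methyl}-5-{3,5-dimethoxy-4-[(triisopropylsilyl)oxy]phenyl}-3-methylideneoxolan-2-one
Product: 10 (4R,5S)-4-{[(tert-butyldimethylsilyl)oxy]methyl}-5-{3,5-dimethoxy-4-[(triisopropylsilyl)oxy]phenyl}-3-methylideneoxolan-2-ol (anomeric mixture)
Conditions: i-Bu2AlH (1.2 equiv), CH2Cl2, −78 °C; aq. potassium sodium tartrate
Reagents that add atoms: none
Why: Partial reduction of a lactone to the lactol by i-Bu2AlH, in which the aluminium hemiacetal survives at −78 °C until work-up and hydride goes 1,2 to the conjugated carbonyl in a non-coordinating solvent, so the ring closed in step 4 and both stereocentres stay intact.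

Step 6
Reactants: 10 (4R,5S)-4-{[(tert-butyldimethylsilyl)oxy]methyl}-5-{3,5-dimethoxy-4-[(triisopropylsilyl)oxy]phenyl}-3-methylideneoxolan-2-ol
Product: 11 tert-butyl{[(2S,3R)-2-{3,5-dimethoxy-4-[(triisopropylsilyl)oxy]phenyl}-4-methylideneoxolan-3-yl]methoxy}dimethylsilane
Conditions: Et3SiH, BF3·OEt2, CH2Cl2, −78 °C; cold NaHCO3 quench
Reagents that add atoms: none
Why: Ionic hydrogenation of a lactol, in which BF3 ionises the hemiacetal to an allylic oxocarbenium ion that Et3SiH captures at the acetal carbon C5 (as in Ferrier-type reductions), leaving the exocyclic alkene and, at −78 °C, the benzylic C2–O1 bond, both silyl ethers and the two stereocentres untouched.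

Step 7
Reactants: 12 4-bromo-2-methoxyphenol
Product: 13 (4-bromo-2-methoxyphenoxy)triisopropylsilane
Conditions: TIPSCl, imidazole, DMF, rt
Reagents that add atoms: triisopropylsilyl chloride, CC(C)[Si](Cl)(C(C)C)C(C)C
Why: Imidazole-promoted phenol silylation masks the acidic phenol for the cross-coupling with a group that leaves in the same fluoride step as the other silyl ethers.

Step 8
Reactants: 11 tert-butyl{[(2S,3R)-2-{3,5-dimethoxy-4-[(triisopropylsilyl)oxy]phenyl}-4-methylideneoxolan-3-yl]methoxy}dimethylsilane; 13 (4-bromo-2-methoxyphenoxy)triisopropylsilane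
Product: 15 tert-butyl{[(2S,3R,4R)-2-{3,5-dimethoxy-4-[(triisopropylsilyl)oxy]phenyl}-4-{3-methoxy-4-[(triisopropylsilyl)oxy]benzyl}oxolan-3-yl]methoxy}dimethylsilane, via alkylborane 14 (not isolated)
Conditions: 9-BBN-H, THF, 0 °C → rt; then 13, PdCl2(dppf)·CH2Cl2 (5 mol%), aq. K3PO4, DMF, 50 °C
Reagents that add atoms: none
Why: Anti-Markovnikov hydroboration followed by B-alkyl Suzuki–Miyaura coupling, in which 9-BBN-H places boron on the terminal methylene carbon and hydrogen on C4 from the ring face opposite the adjacent C3 arm, so the new CH2 substituent lies cis to the arm (4R), and the primary alkyl group then passes from boron to the arylpalladium bromide without touching C4.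

Step 9
Reactants: 15 tert-butyl{[(2S,3R,4R)-2-{3,5-dimethoxy-4-[(triisopropylsilyl)oxy]phenyl}-4-{3-methoxy-4-[(triisopropylsilyl)oxy]benzyl}oxolan-3-yl]methoxy}dimethylsilane
Product: 16 4-[(2S,3R,4R)-4-(4-hydroxy-3-methoxybenzyl)-3-(hydroxymethyl)oxolan-2-yl]-2,6-dimethoxyphenol (5-methoxylariciresinol)
Conditions: Bu4NF, AcOH, THF, 0 °C → rt
Reagents that add atoms: none
Why: Fluoride-induced cleavage of silyl ethers removes the two aryl TIPS groups and the primary TBS group in one operation, and the acetic acid buffer keeps the liberated para-hydroxybenzylic ether away from base-induced quinone methide chemistry, so no stereocentre is at risk.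

Step 10
Reactants: 16 4-[(2S,3R,4R)-4-(4-hydroxy-3-methoxybenzyl)-3-(hydroxymethyl)oxolan-2-yl]-2,6-dimethoxyphenol; 17 (E)-ferulic acid
Product: 18 [(2S,3R,4R)-2-(4-hydroxy-3,5-dimethoxyphenyl)-4-(4-hydroxy-3-methoxybenzyl)oxolan-3-yl]methyl (E)-3-(4-hydroxy-3-methoxyphenyl)prop-2-enoate (CNP0289934.1)
Conditions: PPh3, DIAD, THF, 0 °C → rt
Reagents that add atoms: none
Why: Mitsunobu esterification, in which only the aliphatic primary hydroxyl forms an oxyphosphonium ion and the carboxylic acid, far more acidic than the phenols, is deprotonated first and outcompetes them as nucleophile, so the ester should form chemoselectively with the E-alkene and all three stereocentres untouched (the carbinol carbon is not stereogenic).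

Compound list
1 | tert-butyldimethyl(prop-2-yn-1-yloxy)silane | C#CCO[Si](C)(C)C(C)(C)C | starting material
2 | methyl 4-[(tert-butyldimethylsilyl)oxy]but-2-ynoate | COC(=O)C#CCO[Si](C)(C)C(C)(C)C | intermediate
3 | 2-(iodomethyl)-4,4,5,5-tetramethyl-1,3,2-dioxaborolane | ICB1OC(C)(C)C(C)(C)O1 | starting material
4 | methyl (E)-4-[(tert-butyldimethylsilyl)oxy]-2-(diisobutylalumanyl)but-2-enoate (H and Al cis) | COC(=O)/C(=C\CO[Si](C)(C)C(C)(C)C)[Al](CC(C)C)CC(C)C | intermediate (not isolated)
5 | methyl (Z)-4-[(tert-butyldimethylsilyl)oxy]-2-[(4,4,5,5-tetramethyl-1,3,2-dioxaborolan-2-yl)methyl]but-2-enoate (arm trans to CH2–B) | COC(=O)/C(CB1OC(C)(C)C(C)(C)O1)=C\CO[Si](C)(C)C(C)(C)C | intermediate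
6 | syringaldehyde (4-hydroxy-3,5-dimethoxybenzaldehyde) | COc1cc(C=O)cc(OC)c1O | starting material
7 | 3,5-dimethoxy-4-[(triisopropylsilyl)oxy]benzaldehyde | COc1cc(C=O)cc(OC)c1O[Si](C(C)C)(C(C)C)C(C)C | intermediate
8 | methyl (3R,4S)-3-{[(tert-butyldimethylsilyl)oxy]methyl}-4-{3,5-dimethoxy-4-[(triisopropylsilyl)oxy]phenyl}-2-methylidene-4-[(4,4,5,5-tetramethyl-1,3,2-dioxaborolan-2-yl)oxy]butanoate | COC(=O)C(=C)[C@H](CO[Si](C)(C)C(C)(C)C)[C@H](OB1OC(C)(C)C(C)(C)O1)c1cc(OC)c(O[Si](C(C)C)(C(C)C)C(C)C)c(OC)c1 | intermediate (not isolated)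
9 | (4R,5S)-4-{[(tert-butyldimethylsilyl)oxy]methyl}-5-{3,5-dimethoxy-4-[(triisopropylsilyl)oxy]phenyl}-3-methylideneoxolan-2-one (trans lactone) | O=C1O[C@H](c2cc(OC)c(O[Si](C(C)C)(C(C)C)C(C)C)c(OC)c2)[C@@H](CO[Si](C)(C)C(C)(C)C)C1=C | intermediate
10 | (4R,5S)-4-{[(tert-butyldimethylsilyl)oxy]methyl}-5-{3,5-dimethoxy-4-[(triisopropylsilyl)oxy]phenyl}-3-methylideneoxolan-2-ol (anomeric mixture) | OC1O[C@H](c2cc(OC)c(O[Si](C(C)C)(C(C)C)C(C)C)c(OC)c2)[C@@H](CO[Si](C)(C)C(C)(C)C)C1=C | intermediate
11 | tert-butyl{[(2S,3R)-2-{3,5-dimethoxy-4-[(triisopropylsilyl)oxy]phenyl}-4-methylideneoxolan-3-yl]methoxy}dimethylsilane | C1O[C@H](c2cc(OC)c(O[Si](C(C)C)(C(C)C)C(C)C)c(OC)c2)[C@@H](CO[Si](C)(C)C(C)(C)C)C1=C | intermediate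
12 | 4-bromo-2-methoxyphenol | COc1cc(Br)ccc1O | starting material
13 | (4-bromo-2-methoxyphenoxy)triisopropylsilane | COc1cc(Br)ccc1O[Si](C(C)C)(C(C)C)C(C)C | intermediate
14 | 9-{[(3R,4R,5S)-4-{[(tert-butyldimethylsilyl)oxy]methyl}-5-{3,5-dimethoxy-4-[(triisopropylsilyl)oxy]phenyl}oxolan-3-yl]methyl}-9-borabicyclo[3.3.1]nonane | CC(C)(C)[Si](C)(C)OC[C@H]1[C@@H](CB2C3CCCC2CCC3)CO[C@@H]1c1cc(OC)c(O[Si](C(C)C)(C(C)C)C(C)C)c(OC)c1 | intermediate (not isolated)
15 | tert-butyl{[(2S,3R,4R)-2-{3,5-dimethoxy-4-[(triisopropylsilyl)oxy]phenyl}-4-{3-methoxy-4-[(triisopropylsilyl)oxy]benzyl}oxolan-3-yl]methoxy}dimethylsilane | CC(C)(C)[Si](C)(C)OC[C@H]1[C@@H](Cc2ccc(O[Si](C(C)C)(C(C)C)C(C)C)c(OC)c2)CO[C@@H]1c1cc(OC)c(O[Si](C(C)C)(C(C)C)C(C)C)c(OC)c1 | intermediate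
16 | 4-[(2S,3R,4R)-4-(4-hydroxy-3-methoxybenzyl)-3-(hydroxymethyl)oxolan-2-yl]-2,6-dimethoxyphenol | OC[C@H]1[C@@H](Cc2ccc(O)c(OC)c2)CO[C@@H]1c1cc(OC)c(O)c(OC)c1 | intermediate
17 | (E)-ferulic acid | COc1cc(/C=C/C(=O)O)ccc1O | starting material
18 | [(2S,3R,4R)-2-(4-hydroxy-3,5-dimethoxyphenyl)-4-(4-hydroxy-3-methoxybenzyl)oxolan-3-yl]methyl (E)-3-(4-hydroxy-3-methoxyphenyl)prop-2-enoate | COc1cc(/C=C/C(=O)OC[C@H]2[C@@H](Cc3ccc(O)c(OC)c3)CO[C@@H]2c2cc(OC)c(O)c(OC)c2)ccc1O | target

Total steps: 10. Longest linear sequence: 8 (steps 1, 2, 4, 5, 6, 8, 9, 10).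

Steps most likely to fail

Step 4. The weak chiral acid may fail to turn over the ester-deactivated boronate with a hindered aldehyde, or may discriminate the aldehyde faces poorly, and heating to force conversion would open the uncatalysed racemic channel.

Step 8. Facial discrimination in the hydroboration may be incomplete, or transfer of the β-branched alkyl group from boron to palladium may be slow enough for protodeboronation to win; either fault would surface only in a nonpolar product that is hard to purify. The fallback sets out from methylene oxolane 11 and returns at 15. Hydroboration as in the main route (alkylborane 14) with oxidative work-up (NaBO3·4H2O) should give [(3S,4R,5S)-4-{[(tert-butyldimethylsilyl)oxy]methyl}-5-{3,5-dimethoxy-4-[(triisopropylsilyl)oxy]phenyl}oxolan-3-yl]methanol F1, a polar alcohol from which a minor C4 epimer can be removed by chromatography. Appel iodination (I2, PPh3, imidazole) should give tert-butyl{[(2S,3R,4R)-2-{3,5-dimethoxy-4-[(triisopropylsilyl)oxy]phenyl}-4-(iodomethyl)oxolan-3-yl]methoxy}dimethylsilane F2. A nickel-catalysed reductive cross-electrophile coupling of F2 with aryl bromide 13 [NiBr2(dme), 4,4'-di-tert-butyl-2,2'-bipyridine, Zn, DMA] should then give 15 through an alkyl radical and an arylnickel species, independent of boron-to-palladium transfer.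

Step 10. The oxyphosphonium ion of the β-branched primary alcohol may be displaced sluggishly, so that a phenol oxygen or the hydrazide anion captures it in place of the carboxylate. The fallback sets out from 15 and returns at 18, with every phenol masked during ester formation. HF·pyridine buffered with pyridine (THF, 0 °C) should cleave the primary alkyl TBS ether selectively to give [(2S,3R,4R)-2-{3,5-dimethoxy-4-[(triisopropylsilyl)oxy]phenyl}-4-{3-methoxy-4-[(triisopropylsilyl)oxy]benzyl}oxolan-3-yl]methanol F3. Ferulic acid 17 is bis-silylated (TIPSCl, imidazole, DMF) to triisopropylsilyl (E)-3-{3-methoxy-4-[(triisopropylsilyl)oxy]phenyl}prop-2-enoate F4, and brief K2CO3 in aqueous MeOH/THF at 0 °C hydrolyses the silyl ester alone to (E)-3-{3-methoxy-4-[(triisopropylsilyl)oxy]phenyl}prop-2-enoic acid F5. Steglich esterification of F3 with F5 (EDC·HCl, DMAP, CH2Cl2) should give the tris-TIPS ester of the target F6, and Bu4NF/AcOH in THF should then release 18.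

Further compounds
F1 | step 8 | [(3S,4R,5S)-4-{[(tert-butyldimethylsilyl)oxy]methyl}-5-{3,5-dimethoxy-4-[(triisopropylsilyl)oxy]phenyl}oxolan-3-yl]methanol | CC(C)(C)[Si](C)(C)OC[C@H]1[C@@H](CO)CO[C@@H]1c1cc(OC)c(O[Si](C(C)C)(C(C)C)C(C)C)c(OC)c1
F2 | step 8 | tert-butyl{[(2S,3R,4R)-2-{3,5-dimethoxy-4-[(triisopropylsilyl)oxy]phenyl}-4-(iodomethyl)oxolan-3-yl]methoxy}dimethylsilane | CC(C)(C)[Si](C)(C)OC[C@H]1[C@@H](CI)CO[C@@H]1c1cc(OC)c(O[Si](C(C)C)(C(C)C)C(C)C)c(OC)c1
F3 | step 10 | [(2S,3R,4R)-2-{3,5-dimethoxy-4-[(triisopropylsilyl)oxy]phenyl}-4-{3-methoxy-4-[(triisopropylsilyl)oxy]benzyl}oxolan-3-yl]methanol | OC[C@H]1[C@@H](Cc2ccc(O[Si](C(C)C)(C(C)C)C(C)C)c(OC)c2)CO[C@@H]1c1cc(OC)c(O[Si](C(C)C)(C(C)C)C(C)C)c(OC)c1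
F4 | step 10 | triisopropylsilyl (E)-3-{3-methoxy-4-[(triisopropylsilyl)oxy]phenyl}prop-2-enoate | COc1cc(/C=C/C(=O)O[Si](C(C)C)(C(C)C)C(C)C)ccc1O[Si](C(C)C)(C(C)C)C(C)C
F5 | step 10 | (E)-3-{3-methoxy-4-[(triisopropylsilyl)oxy]phenyl}prop-2-enoic acid | COc1cc(/C=C/C(=O)O)ccc1O[Si](C(C)C)(C(C)C)C(C)C
F6 | step 10 | [(2S,3R,4R)-2-{3,5-dimethoxy-4-[(triisopropylsilyl)oxy]phenyl}-4-{3-methoxy-4-[(triisopropylsilyl)oxy]benzyl}oxolan-3-yl]methyl (E)-3-{3-methoxy-4-[(triisopropylsilyl)oxy]phenyl}prop-2-enoate | COc1cc(/C=C/C(=O)OC[C@H]2[C@@H](Cc3ccc(O[Si](C(C)C)(C(C)C)C(C)C)c(OC)c3)CO[C@@H]2c2cc(OC)c(O[Si](C(C)C)(C(C)C)C(C)C)c(OC)c2)ccc1O[Si](C(C)C)(C(C)C)C(C)C
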